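The north-east run held less target than the north run, 63.6% against 78.5% of the substrate charged as means of their readings, and I wanted to know what that gap was worth for the new flask.

| setting | north | north-east | north-west | flask |
|---|---|---|---|---|
| substrate | 14 mM | 22 mM | 10 mM | 10 mM |
| gas | 0.38 mM (held) | 0.38 mM (held) | 0.38 mM (held) | 0.38 mM (held) |
| free catalyst | 65 µM | 65 µM | 32 µM | 65 µM |
| remark | run made earlier | run made earlier | run made earlier |  |
| time |  |  |  | 3.0 d |

| run | time / h | substrate / % | target / % |
|---|---|---|---|
| north | 10.0 | 0 | 79.2 |
| north | 20.0 | 0 | 78.3 |
| north | 30.0 | 0 | 78.5 |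
| north | 40.0 | 0.5 | 78.0 |
| north-east | 10.0 | 0 | 63.0 |
| north-east | 20.0 | 0 | 62.1 |
| north-east | 30.0 | 0.4 | 65.0 |
| north-east | 40.0 | 2.3 | 64.4 |
| north-west | 5.00 | 0 | 81.1 |
| north-west | 15.0 | 0.7 | 80.1 |
| north-west | 30.0 | 0.7 | 79.7 |
| north-west | 40.0 | 0 | 77.6 |

(readings scatter by 1 percentage point)

- the earlier runs were read with a standard deviation of 1 percentage point
- at the start none of the gas is in solution
- the reaction counts as stopped when no species that holds the substrate changes by six tenths of a point or more over the second half of the time

- which holds at 3.0 d: what has brought the reaction to rest, or that it has not come to rest (no working catalyst is left / all of the substrate has reacted / forward and back rates have come level / it is still moving)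
- how much of the substrate has reacted by 3.0 d
- how much target there is at 3.0 d, in percent of the substrate charged
- amount of target if the flask were left three thousand times as long, in percent of the substrate charged

I read the tables row by row. The first readings of the three runs, taken well before 3.0 d, showed no substrate, so I expected none in the flask at the asked time. Target then stayed level within the scatter, which is why I averaged it.

The north row lacked 21.5% of its charge and the north-east row 36.4%. Dividing each by its substrate charge gave 0.0154 mM⁻¹ and 0.0165 mM⁻¹, which are close. I called their mean ℓ, 0.0159 mM⁻¹, the loss per millimolar: the share of the charge that fails to become target for each millimolar charged, at 65 µM free catalyst.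

The north-west row, with about half the free catalyst, had a mean of 79.6%, which read as a loss per millimolar of 0.0204 mM⁻¹, more than ℓ, but that run had another free catalyst charge, so I kept it out of ℓ. For the flask, ℓ gave me 84.1% target, both at 3.0 d and after long standing.

The forecast said all of the substrate has reacted, with 100% reacted, 80% target at 3.0 d and 80% in the long run, noting that “no visible equilibrium or slow return is happening”. My figure stood above its figure.

The flask gave this: all of the substrate has reacted, with 100% reacted, 86.1% target at 3.0 d and 86.1% in the long run.

    substrate + free catalyst → catalyst intermediate A (k = 23.0 M⁻¹ s⁻¹)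
    catalyst intermediate A ⇌ catalyst intermediate B (K = 0.150, k = 0.0860 s⁻¹)
    reagent + catalyst intermediate B ⇌ catalyst intermediate C (K = 2500 M⁻¹, k = 2900 M⁻¹ s⁻¹)
    catalyst intermediate C ⇌ by-product + catalyst intermediate D (K = 0.0110 M, k = 14.0 s⁻¹)
    catalyst intermediate D → free catalyst + target (k = 24.0 s⁻¹)
    2 substrate → homo dimer (k = 0.00510 M⁻¹ s⁻¹)
    gas ⇌ reagent, rate k7*(csat - [reagent]) (kL = 0.00970 s⁻¹)

At the start of the flask, the step of substrate with free catalyst used substrate 15 times as fast as the step to homo dimer. By 3.00 d the flask held 86.1% target beside 13.9% homo dimer, each homo dimer counted as two substrate. That is a loss per millimolar of 0.0139 mM⁻¹, a little under ℓ. For the neighbour flask with 40 mM substrate, ℓ gives 36.4% target, and that flask held 43.4%.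

The readings are simulated with constants of no real substance; noise was put on by code.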